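**Retrosynthetic overview**
1. Target 11 ⇒ 1,3-prototropic shift (C2-H to C10-H) ⇒ β,γ-enone spiro adduct 10.
2. 10 ⇒ [4+2] disconnection of C2–C4' and C14–C15' ⇒ cross-conjugated dienone 9 (diene C2=C1–C10=C14, 11S series) + α-methylene cyclopentanone 7 (dienophile C4'=C15', 11R series), as in the presumed biogenesis.
3. 9 ⇒ ketone 5 by in-flask dehydrogenation; 5 and 7 ⇒ C3 allylic oxidation of the C11-epimeric dihydro lactones 2 and 3.
4. 2 and 3 ⇒ face-divergent reduction of the lactone methylene of dehydrocostus lactone 1.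
5. Ring order: the 5-7-5 rings of both halves come ready-made from 1; the only ring formed is the spiro-cyclohexene, last, in the cycloaddition cascade.

Assumption: dehydrocostus lactone (main lactone of commercial costus root oil) counts as a cheap commercial starting material; the target SMILES is read as 5αH,6βH,7αH,10βH,11S in the cyclopentenone half and 1'αH,5'αH,6'βH,7'αH,11'R in the spiro half, with the C4'–C2 bond on the α-face of the spiro half (guaianolide numbering, primes for the spiro-cyclopentanone half).

**Step 1**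
Reactants: 1 dehydrocostus lactone
Product: 2 mokko lactone ((11S)-11β,13-dihydrodehydrocostus lactone)
Conditions: NaBH4 (1.5 equiv), MeOH, 0 °C, 30 min; aq. NH4Cl
Reagents that add atoms: none
Why: Chemoselective conjugate reduction (1,4-hydride addition) of the only conjugated alkene, the α-methylene-γ-lactone; the lactone enolate is protonated at C11 on the β-face, anti to the axial H-7, giving the more stable 11S epimer (methyl α, trans to C8).

**Step 2**
Reactants: 1 dehydrocostus lactone
Product: 3 11-epi-mokko lactone ((11R)-11α,13-dihydrodehydrocostus lactone)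
Conditions: Ru(OAc)2[(S)-BINAP] (2 mol %), H2 (100 atm), CH2Cl2, 50 °C
Reagents that add atoms: none
Why: Noyori–Takaya asymmetric hydrogenation of an α-methylene-γ-butyrolactone: the lactone carbonyl binds divalent ruthenium so only C11=C13 is reduced, and the ligand antipode (chosen by analogy with the parent lactone, which gives the (R)-α-methyl lactone) delivers H2 to the α-face against the substrate's β-face bias, setting 11R; any 11S co-product is compound 2 and feeds step 3.

**Step 3**
Reactants: 2 mokko lactone
Product: 5 (11S)-3-oxoguaia-4(15),10(14)-dien-12,6α-olide (11β,13-dihydrodehydrozaluzanin C), via allylic alcohol 4 (not isolated)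
Conditions: SeO2 (0.5 equiv), t-BuOOH (5.5 M in decane, 2.5 equiv), CH2Cl2, 0 → 23 °C; then activated MnO2 (20 equiv), 23 °C
Reagents that add atoms: tert-butyl hydroperoxide, CC(C)(C)OO; selenium dioxide, O=[Se]=O (oxygen carrier)
Why: Riley–Sharpless allylic oxidation (ene reaction, then [2,3]-sigmatropic shift) hydroxylates C3, the cyclopentane CH2 next to C4=C15, from the convex α-face, and MnO2 then oxidises the allylic alcohol and destroys residual peroxide, so both C3 epimers converge on the enone and no stereocentre remains at C3.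

**Step 4**
Reactants: 3 11-epi-mokko lactone
Product: 7 (11R)-3-oxoguaia-4(15),10(14)-dien-12,6α-olide (11α,13-dihydrodehydrozaluzanin C), via allylic alcohol 6 (not isolated)
Conditions: SeO2 (0.5 equiv), t-BuOOH (5.5 M in decane, 2.5 equiv), CH2Cl2, 0 → 23 °C; then activated MnO2 (20 equiv), 23 °C
Reagents that add atoms: tert-butyl hydroperoxide, CC(C)(C)OO; selenium dioxide, O=[Se]=O (oxygen carrier)
Why: Same Riley–Sharpless allylic oxidation and MnO2 allylic-alcohol oxidation as in step 3; the conditions are neutral, so the kinetically set, less stable 11R centre is not epimerised.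

**Step 5**
Reactants: 5 (11S)-3-oxoguaia-4(15),10(14)-dien-12,6α-olide; 7 (11R)-3-oxoguaia-4(15),10(14)-dien-12,6α-olide
Product: 11 CNP0240988.1 (target spiro dimer), via silyl enol ether 8 (not isolated), via trienone 9 (not isolated), via Diels-Alder adduct 10 (not isolated)
Conditions: 5, TMSOTf (1.15 equiv), Et3N (1.5 equiv), CH2Cl2, 0 °C; evaporate; 7 (3 equiv), Pd(OAc)2 (1.05 equiv), degassed MeCN, Ar, 23 → 40 °C; then Et3N (5 equiv), 23 °C
Reagents that add atoms: none
Why: Soft enolisation gives the only possible enol ether 8, Saegusa–Ito oxidation (syn β-hydride loss of H-1α) releases the s-cis-locked dienone 9 in the presence of excess 7, an "ortho"-selective intermolecular Diels–Alder reaction joins C14–C15' and C2–C4' on the convex α-face of 7 (sets spiro C4'; diene face and endo/exo are erased later), and Et3N then effects a 1,3-prototropic shift of H-2β to the β-face of C10 (same face as the departing proton, the α-face being screened by the spiro-linked bicycle) to give the conjugated enone with H-10β; argon prevents autoxidation at C10.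

**Compound list**
1 | dehydrocostus lactone (1αH,5αH,6βH,7αH-guaia-4(15),10(14),11(13)-trien-12,6α-olide) | C=C1CC[C@H]2C(=C)CC[C@@H]3[C@H](OC(=O)C3=C)[C@H]21 | starting material
2 | mokko lactone ((11S)-11β,13-dihydrodehydrocostus lactone; 11βH, methyl α) | C=C1CC[C@H]2C(=C)CC[C@@H]3[C@H](OC(=O)[C@H]3C)[C@H]21 | intermediate
3 | 11-epi-mokko lactone ((11R)-11α,13-dihydrodehydrocostus lactone; 11αH, methyl β) | C=C1CC[C@H]2C(=C)CC[C@@H]3[C@H](OC(=O)[C@@H]3C)[C@H]21 | intermediate
4 | (3R,11S)-3α-hydroxyguaia-4(15),10(14)-dien-12,6α-olide (11β,13-dihydro-3-epizaluzanin C; minor 3β epimer converges) | C=C1[C@H](O)C[C@H]2C(=C)CC[C@@H]3[C@H](OC(=O)[C@H]3C)[C@H]21 | intermediate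
5 | (11S)-3-oxoguaia-4(15),10(14)-dien-12,6α-olide (11β,13-dihydrodehydrozaluzanin C) | C=C1C(=O)C[C@H]2C(=C)CC[C@@H]3[C@H](OC(=O)[C@H]3C)[C@H]21 | intermediate
6 | (3R,11R)-3α-hydroxyguaia-4(15),10(14)-dien-12,6α-olide | C=C1[C@H](O)C[C@H]2C(=C)CC[C@@H]3[C@H](OC(=O)[C@@H]3C)[C@H]21 | intermediate
7 | (11R)-3-oxoguaia-4(15),10(14)-dien-12,6α-olide (11α,13-dihydrodehydrozaluzanin C) | C=C1C(=O)C[C@H]2C(=C)CC[C@@H]3[C@H](OC(=O)[C@@H]3C)[C@H]21 | intermediate
8 | (11S)-3-(trimethylsilyloxy)guaia-2,4(15),10(14)-trien-12,6α-olide | C=C1C(O[Si](C)(C)C)=C[C@H]2C(=C)CC[C@@H]3[C@H](OC(=O)[C@H]3C)[C@H]21 | intermediate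
9 | (11S)-3-oxoguaia-1,4(15),10(14)-trien-12,6α-olide (5αH) | C=C1C(=O)C=C2C(=C)CC[C@@H]3[C@H](OC(=O)[C@H]3C)[C@H]21 | intermediate
10 | Diels–Alder adduct: Δ1(10) β,γ-enone with H-2β, C2–C4' and C14–C15' bonds, C2 on the α-face of spiro C4' | C=C1C(=O)[C@H]2C3=C(CC[C@@H]4[C@H](OC(=O)[C@H]4C)[C@@H]13)CC[C@]21C(=O)C[C@H]2C(=C)CC[C@@H]3[C@H](OC(=O)[C@@H]3C)[C@H]21 | intermediate
11 | CNP0240988.1 (Δ1(2)-3-one, 10βH, 11S; spiro half 11'R) | C=C1C(=O)C2=C3[C@@H](CC[C@@H]4[C@H](OC(=O)[C@H]4C)[C@@H]13)CC[C@]21C(=O)C[C@H]2C(=C)CC[C@@H]3[C@H](OC(=O)[C@@H]3C)[C@H]21 | target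

**Step count and risks**
Total steps: 5. Longest linear sequence: 3 (1 → 2 → 5 → 11, or 1 → 3 → 7 → 11).

Most likely to fail, first: step 5. The dienone 9 can dimerise with itself, Pd–H can scramble alkenes, and C10 may be protonated on the wrong face or equilibrate (the relative stability of the two C10 epimers is not known). The fallback sets out from 5 (through its silyl enol ether 8) and comes back at 10. Compound 8 is quenched with PhSeCl (CH2Cl2, −78 °C) to the isolable 2α-phenylselanyl ketone F1. F1 is oxidised with mCPBA at −78 °C, in the absence of 7, to the selenoxide F2. Then 7 (3 equiv) and i-Pr2NH are added and the flask is warmed to 0–23 °C. Metal-free syn-elimination (H-1α is cis to the α-selenium) releases 9 slowly into excess dienophile, and adduct 10 is isolated. Its isomerisation to 11 can then be run separately, with Et3N in a non-polar solvent.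

Second: step 2. The hydrogenation is mismatched with the substrate's facial bias, and the two isolated methylenes may be reduced or isomerised. The fallback sets out from 1 and comes back at 3. The lactone is opened with NaOH (aq. MeOH) to the sodium 6α-hydroxy-guaia-4(15),10(14),11(13)-trien-12-oate F3. This acyclic acrylate is hydrogenated with carboxylate direction (Ru(OAc)2[(R)-BINAP], H2, MeOH; ligand antipode by analogy with 2-substituted acrylic acids) to the sodium (11R)-hydroxy acid salt F4. Acidification (aq. HCl) closes the trans lactone to 3.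

Third: step 3 (step 4 uses the same chemistry). Selenium may also oxidise C9, and the telescoped MnO2 stage may stall. The fallback sets out from 1 and comes back at 5. Allylic hydroxylation is run first on 1 itself (SeO2, t-BuOOH, CH2Cl2), the substrate for which this reaction is best established, giving isolated 3-epizaluzanin C F5. NaBH4 in MeOH at 0 °C then reduces only the lactone methylene to give 4, now isolated, and Dess–Martin periodinane (CH2Cl2, NaHCO3) oxidises 4 to 5.

**Further compounds**
F1 | step 5 | (11S)-3-oxo-2α-(phenylselanyl)guaia-4(15),10(14)-dien-12,6α-olide | C=C1C(=O)[C@H]([Se]c4ccccc4)[C@H]2C(=C)CC[C@@H]3[C@H](OC(=O)[C@H]3C)[C@H]21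
F2 | step 5 | selenoxide of F1 (mixture at selenium) | C=C1C(=O)[C@H]([Se](=O)c4ccccc4)[C@H]2C(=C)CC[C@@H]3[C@H](OC(=O)[C@H]3C)[C@H]21
F3 | step 2 | sodium 6α-hydroxyguaia-4(15),10(14),11(13)-trien-12-oate | C=C1CC[C@H]2C(=C)CC[C@@H](C(=C)C(=O)[O-])[C@H](O)[C@H]21.[Na+]
F4 | step 2 | sodium (11R)-6α-hydroxyguaia-4(15),10(14)-dien-12-oate | C=C1CC[C@H]2C(=C)CC[C@@H]([C@@H](C)C(=O)[O-])[C@H](O)[C@H]21.[Na+]
F5 | step 3 | 3-epizaluzanin C ((3R)-3α-hydroxydehydrocostus lactone) | C=C1[C@H](O)C[C@H]2C(=C)CC[C@@H]3[C@H](OC(=O)C3=C)[C@H]21
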